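All runs were generated by integration with made-up constants; scatter was added.

Time first: this flask is read at 2.0 d, and the dosing lasts 50 h, so 96.0% of the E has gone in by then.

- Saturday's: E 0.050 M (fed, over 50 h); L 0.38 M; G 1.4 mM; run made earlier
- flask: E 0.050 M (fed, over 50 h); L 0.250 M; G 1.4 mM; time 2.0 d

Saturday's run (percent of the E charged)

| time / h | Q / % | E / % |
|---|---|---|
| 4.00 | 0 | 9 |
| 8.00 | 1 | 18 |
| 10.0 | 0 | 19 |
| 15.0 | 0 | 24 |

(readings scatter by 2 percentage points)

- concentration of Q at 2.0 d, in M
- concentration of E at 2.0 d, in M
- concentration of X at 2.0 d, in M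

- steps thought possible: E + X <-> D; D -> G + Q; J -> X; L + G <-> J
- percentages count the whole charge, also what has not yet gone in

I carry one quantity from Saturday's run: the clearing constant, the share of free E turned over per hour, a pseudo-first-order constant. While E is dosed, the lost share grows as the square of the time. Fed share minus E and the reading of Q both estimate that lost share. I therefore weight each reading by its time squared:

kS = 0.0105 h⁻¹

Each reading scatters by 2 percentage points, so this constant is rough.

I reckon two extreme versions of this flask. If nothing reacts, E is the whole fed share, 96.0%. If L makes no difference, steady inflow against first-order loss gives: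

E = (1 − exp(−kS·t)) / (kS·tf) = 75.3%

This flask has 0.250 M of L against Saturday's 0.38 M. I expect less L to slow the loss, so I scale the constant in proportion:

k = 0.00694 h⁻¹, E = 81.7%, Q = 14.3%

That E is more than the second extreme and less than the first. The readings show no catalyst form, so they give me no figure for X.

The forecast says 0.005 M of Q, 0.042 M of E and 2.000 × 10⁻⁴ M of X, adding “Lower L here may slow this further.”

At 2.00 d this flask holds 0.0413 M of E, which is 82.6% of the E charge, and 0.00659 M of Q, which is 13.2%, against my 81.7% and 14.3%; it holds 0.00107 M of X.

    E + X ⇌ D (K = 3.32 M⁻¹, k = 0.655 M⁻¹ min⁻¹)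
    D → G + Q (k = 0.0321 min⁻¹)
    J → X (k = 0.0346 min⁻¹)
    L + G ⇌ J (K = 200 M⁻¹, k = 0.184 M⁻¹ min⁻¹)

E + X and D relax with a half-life of 0.0513 h by this step alone, far shorter than the 2.0 d of the run. X, the resting state, holds 76.2% of the catalyst and D holds 8.97%. With 0.0024 M of G, 0.0105 h⁻¹ scaled by L and G becomes 0.0119 h⁻¹ and gives E 73.1%; that flask holds 74.3%.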